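## Retrosynthetic overview

1. Target 19 ⇐ tris-MOM ether 18 by global acetal cleavage. Both vinyl groups ⇐ the two C–B bonds of the bis(tertiary boronic ester) 15 by double Zweifel olefination with retention.
2. Key disconnection, made twice in one flask: each quaternary C–CH2 bond of 15. The benzylic carbinol carbon of bis-carbamate 12 (the former acetophenone C=O carbon, normally an acceptor) is used as a configurationally stable α-oxygenated carbanion. It is joined to the boron-bound donor carbon of homogeranyl boronate 4 by borylation and 1,2-metallate shift, so carbinol chirality becomes quaternary-carbon chirality.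
3. 12 ⇐ diaryl ether diol 11 ⇐ Ullmann C–O coupling of bromide 7 (ring B) with phenol 10 (ring A). Each comes from a commercial acetophenone by MOM protection and Noyori transfer hydrogenation with enantiomeric catalysts.
4. 4 ⇐ geranyl bromide + CH2(Bpin)2 by deborylative alkylation.
5. No ring is constructed: rings A and B are bought as arenes and are joined through the ether oxygen before either side chain is attached.

Assumption: the SMILES is read literally, i.e. (R) at the quaternary carbon on ring A (the ring with two free OH), (S) at the one on ring B, and both chain C6 alkenes E.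

## Route

Step 1
Reactants: 1 geranyl bromide, 2 bis(pinacolatoboryl)methane
Product: 4 homogeranyl pinacol boronate 2-[(3E)-4,8-dimethylnona-3,7-dien-1-yl]-4,4,5,5-tetramethyl-1,3,2-dioxaborolane, via sodium α-boryl carbanion 3 (not isolated)
Conditions: 2 (1.5 equiv), NaOtBu (1.4 equiv), THF, 10 min; then 1, 0 °C → rt
Reagents that add atoms: none
Why: Alkoxide-promoted deborylative alkylation: tert-butoxide removes one boron from 2 to give the α-boryl carbanion 3, which displaces the primary allylic bromide of 1 in an SN2 sense without touching the E-alkene, giving the one-carbon-homologated primary boronate in a single operation.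

Step 2
Reactants: 5 1-(3-bromo-2-hydroxyphenyl)ethan-1-one
Product: 6 1-[3-bromo-2-(methoxymethoxy)phenyl]ethan-1-one
Conditions: NaH, MOMCl, DMF, 0 °C → rt
Reagents that add atoms: chloromethyl methyl ether (MOMCl), COCCl
Why: Williamson-type O-alkylation (MOM protection) of the sodium phenoxide; the acetal masks the phenol ortho to the future benzylic carbanion and survives base, organolithiums, I2 and NaOMe.

Step 3
Reactants: 6 1-[3-bromo-2-(methoxymethoxy)phenyl]ethan-1-one
Product: 7 (1S)-1-[3-bromo-2-(methoxymethoxy)phenyl]ethan-1-ol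
Conditions: RuCl[(S,S)-TsDPEN](p-cymene) (1 mol %), HCO2H/Et3N (5:2), 30 °C
Reagents that add atoms: none
Why: Noyori asymmetric transfer hydrogenation: the (S,S) catalyst delivers hydride in the same facial sense as acetophenone → (S)-1-phenylethanol, setting the (S)-carbinol centre that later becomes the ring B quaternary centre (aryl bromide and MOM ether are inert; ee checked and upgraded by crystallisation if needed).

Step 4
Reactants: 8 1-(3,4,5-trihydroxyphenyl)ethan-1-one
Product: 9 1-[3-hydroxy-4,5-bis(methoxymethoxy)phenyl]ethan-1-one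
Conditions: MOMCl (2.05 equiv), K2CO3 (2.1 equiv), acetone, 0 °C → rt
Reagents that add atoms: chloromethyl methyl ether (MOMCl), COCCl
Why: Acidity-controlled Williamson etherification: the 4-OH para to the acetyl group is the most acidic and reacts first, after which either of the two equivalent flanking OH groups gives the same 4,5-bis-ether, so 9 is the main product (expected about 50 %; mono- and tris-ethers are separated and recycled).

Step 5
Reactants: 9 1-[3-hydroxy-4,5-bis(methoxymethoxy)phenyl]ethan-1-one
Product: 10 (1R)-1-[3-hydroxy-4,5-bis(methoxymethoxy)phenyl]ethan-1-ol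
Conditions: RuCl[(R,R)-TsDPEN](p-cymene) (1 mol %), HCO2H/Et3N (5:2), 40 °C
Reagents that add atoms: none
Why: Noyori asymmetric transfer hydrogenation with the enantiomeric catalyst gives the (R)-carbinol (the free phenol is tolerated), fixing the centre that later becomes the ring A quaternary centre.

Step 6
Reactants: 7 (1S)-1-[3-bromo-2-(methoxymethoxy)phenyl]ethan-1-ol, 10 (1R)-1-[3-hydroxy-4,5-bis(methoxymethoxy)phenyl]ethan-1-ol
Product: 11 (1S)-1-[3-{5-[(1R)-1-hydroxyethyl]-2,3-bis(methoxymethoxy)phenoxy}-2-(methoxymethoxy)phenyl]ethan-1-ol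
Conditions: CuI (10 mol %), picolinic acid (20 mol %), K3PO4 (2 equiv), DMSO, 90 °C
Reagents that add atoms: none
Why: Ullmann-type CuI-catalysed C–O coupling with a ligand that tolerates ortho-alkoxy groups on both partners; the phenoxide of 10 is arylated far faster than the secondary alkoxides and neither carbinol centre is touched.

Step 7
Reactants: 11 diaryl ether diol
Product: 12 (1R)-1-{3-[3-{(1S)-1-[(diisopropylcarbamoyl)oxy]ethyl}-2-(methoxymethoxy)phenoxy]-4,5-bis(methoxymethoxy)phenyl}ethyl N,N-diisopropylcarbamate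
Conditions: NaH (2.6 equiv), iPr2NCOCl (2.6 equiv), THF, 0 → 50 °C
Reagents that add atoms: N,N-diisopropylcarbamoyl chloride, CC(C)N(C(C)C)C(Cl)=O
Why: O-Carbamoylation of both sodium alkoxides with retention (no bond to a stereocentre is broken), installing the groups that direct the benzylic lithiation and later act as leaving groups.

Step 8
Reactants: 12 bis-carbamate, 4 homogeranyl pinacol boronate
Product: 15 bis(tertiary pinacol boronic ester) in which each benzylic carbon bears CH3 and Bpin and the (3E)-4,8-dimethylnona-3,7-dienyl chain with (R) at ring A and (S) at ring B, via dilithio bis-carbamate 13 (not isolated), via dilithium bis-boronate complex 14 (not isolated)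
Conditions: s-BuLi (2.6 equiv), Et2O, −78 °C, 1 h; 4 (3 equiv), −78 °C, 2 h; MgBr2 in MeOH, −78 °C → rt, 16 h
Reagents that add atoms: none
Why: Twofold lithiation–borylation: each carbamate-directed deprotonation gives a configurationally stable α-oxygenated benzylic carbanion with retention (the carbinol carbon, an acceptor at the carbonyl level, acting as donor), which adds to the boron of 4 with retention, and the homogeranyl group then shifts from boron to carbon anti to the departing carbamate with inversion, so the (R)- and (S)-carbinol centres are transferred stereospecifically to the two quaternary carbons and both C–C bonds form in one flask (MgBr2/MeOH suppresses reversal of the electron-rich boronate complexes).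

Step 9
Reactants: 15 bis(tertiary pinacol boronic ester)
Product: 18 tris(methoxymethyl) ether of the target, via dilithium bis(vinylboronate) complex 16 (not isolated), via bis(β-iodoalkyl boronic ester) 17 (not isolated)
Conditions: CH2=CHLi (6 equiv, from Sn(CH=CH2)4 + n-BuLi), THF, −78 °C; I2 (6 equiv) in MeOH, −78 °C; NaOMe in MeOH, −78 °C → rt; Na2S2O3 quench
Reagents that add atoms: vinyllithium, [Li]C=C (made in the flask from tetravinylstannane, C=C[Sn](C=C)(C=C)C=C, and n-BuLi)
Why: Twofold Zweifel olefination: I2 activates each vinylboronate complex so that the tertiary alkyl group migrates from boron to carbon with retention, and methoxide-induced anti-elimination of the β-iodo boronic esters releases the two terminal vinyl groups, completing both quaternary centres in the target configuration (at −78 °C iodine reacts with the boronate complex in preference to the trisubstituted alkenes).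

Step 10
Reactants: 18 tris(methoxymethyl) ether of the target
Product: 19 5-[(3R,6E)-3,7,11-trimethyldodeca-1,6,10-trien-3-yl]-3-{2-hydroxy-3-[(3S,6E)-3,7,11-trimethyldodeca-1,6,10-trien-3-yl]phenoxy}benzene-1,2-diol
Conditions: HCl (1 M in MeOH/THF), degassed, 0 °C → rt, argon
Reagents that add atoms: none
Why: Acid-catalysed acetal exchange (MOM cleavage) frees the three phenols under conditions routinely tolerated by geranyl-type chains; no stereocentre is involved and exclusion of air protects the catechol.

## Compound list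

1 | geranyl bromide, (2E)-1-bromo-3,7-dimethylocta-2,6-diene | CC(C)=CCC/C(C)=C/CBr | starting material
2 | bis(pinacolatoboryl)methane, 2,2'-methylenebis(4,4,5,5-tetramethyl-1,3,2-dioxaborolane) | CC1(C)OB(CB2OC(C)(C)C(C)(C)O2)OC1(C)C | starting material
3 | sodium (4,4,5,5-tetramethyl-1,3,2-dioxaborolan-2-yl)methanide (formed in the flask) | [Na+].[CH2-]B1OC(C)(C)C(C)(C)O1 | intermediate
4 | homogeranyl pinacol boronate, 2-[(3E)-4,8-dimethylnona-3,7-dien-1-yl]-4,4,5,5-tetramethyl-1,3,2-dioxaborolane | CC(C)=CCC/C(C)=C/CCB1OC(C)(C)C(C)(C)O1 | intermediate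
5 | 1-(3-bromo-2-hydroxyphenyl)ethan-1-one | CC(=O)c1cccc(Br)c1O | starting material
6 | 1-[3-bromo-2-(methoxymethoxy)phenyl]ethan-1-one | CC(=O)c1cccc(Br)c1OCOC | intermediate
7 | (1S)-1-[3-bromo-2-(methoxymethoxy)phenyl]ethan-1-ol | C[C@H](O)c1cccc(Br)c1OCOC | intermediate
8 | 1-(3,4,5-trihydroxyphenyl)ethan-1-one | CC(=O)c1cc(O)c(O)c(O)c1 | starting material
9 | 1-[3-hydroxy-4,5-bis(methoxymethoxy)phenyl]ethan-1-one | CC(=O)c1cc(O)c(OCOC)c(OCOC)c1 | intermediate
10 | (1R)-1-[3-hydroxy-4,5-bis(methoxymethoxy)phenyl]ethan-1-ol | C[C@@H](O)c1cc(O)c(OCOC)c(OCOC)c1 | intermediate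
11 | (1S)-1-[3-{5-[(1R)-1-hydroxyethyl]-2,3-bis(methoxymethoxy)phenoxy}-2-(methoxymethoxy)phenyl]ethan-1-ol | C[C@@H](O)c1cc(OCOC)c(OCOC)c(Oc2cccc([C@H](C)O)c2OCOC)c1 | intermediate
12 | bis(N,N-diisopropylcarbamate) of 11; ring A carbinol (R), ring B carbinol (S) | C[C@@H](OC(=O)N(C(C)C)C(C)C)c1cc(OCOC)c(OCOC)c(Oc2cccc([C@H](C)OC(=O)N(C(C)C)C(C)C)c2OCOC)c1 | intermediate
13 | dilithio bis-carbamate: 12 with each benzylic H replaced by Li with retention (formed in the flask) | C[C@@]([Li])(OC(=O)N(C(C)C)C(C)C)c1cc(OCOC)c(OCOC)c(Oc2cccc([C@]([Li])(C)OC(=O)N(C(C)C)C(C)C)c2OCOC)c1 | intermediate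
14 | dilithium bis-boronate complex: each benzylic carbon bonded to the tetracoordinate boron of 4, carbamate still in place (formed in the flask) | C[C@@]([B-]1(CC/C=C(\C)CCC=C(C)C)OC(C)(C)C(C)(C)O1)(OC(=O)N(C(C)C)C(C)C)c1cc(OCOC)c(OCOC)c(Oc2cccc([C@]([B-]3(CC/C=C(\C)CCC=C(C)C)OC(C)(C)C(C)(C)O3)(C)OC(=O)N(C(C)C)C(C)C)c2OCOC)c1.[Li+].[Li+] | intermediate
15 | bis(tertiary pinacol boronic ester): each benzylic carbon bears CH3, Bpin and the (3E)-4,8-dimethylnona-3,7-dienyl chain; (R) at ring A, (S) at ring B; three MOM ethers | C[C@@](CC/C=C(\C)CCC=C(C)C)(B1OC(C)(C)C(C)(C)O1)c1cc(OCOC)c(OCOC)c(Oc2cccc([C@](CC/C=C(\C)CCC=C(C)C)(C)B3OC(C)(C)C(C)(C)O3)c2OCOC)c1 | intermediate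
16 | dilithium bis(vinylboronate) complex of 15 (formed in the flask) | C[C@@](CC/C=C(\C)CCC=C(C)C)([B-]1(C=C)OC(C)(C)C(C)(C)O1)c1cc(OCOC)c(OCOC)c(Oc2cccc([C@](CC/C=C(\C)CCC=C(C)C)(C)[B-]3(C=C)OC(C)(C)C(C)(C)O3)c2OCOC)c1.[Li+].[Li+] | intermediate
17 | bis(β-iodoalkyl boronic ester): each quaternary carbon bonded to CH(Bpin)CH2I, new CH(B) centres undefined (formed in the flask) | C[C@@](CC/C=C(\C)CCC=C(C)C)(C(CI)B1OC(C)(C)C(C)(C)O1)c1cc(OCOC)c(OCOC)c(Oc2cccc([C@](CC/C=C(\C)CCC=C(C)C)(C)C(CI)B3OC(C)(C)C(C)(C)O3)c2OCOC)c1 | intermediate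
18 | tris(methoxymethyl) ether of 19; (3R) side chain on ring A, (3S) on ring B | C=C[C@@](C)(CC/C=C(\C)CCC=C(C)C)c1cc(OCOC)c(OCOC)c(Oc2cccc([C@](C)(C=C)CC/C=C(\C)CCC=C(C)C)c2OCOC)c1 | intermediate
19 | 5-[(3R,6E)-3,7,11-trimethyldodeca-1,6,10-trien-3-yl]-3-{2-hydroxy-3-[(3S,6E)-3,7,11-trimethyldodeca-1,6,10-trien-3-yl]phenoxy}benzene-1,2-diol (CNP0325484.1) | C=C[C@@](C)(CC/C=C(\C)CCC=C(C)C)c1cc(O)c(O)c(Oc2cccc([C@](C)(C=C)CC/C=C(\C)CCC=C(C)C)c2O)c1 | target

## Step count and risks

Total steps: 10. Longest linear sequence: 7 steps (5 → 6 → 7 → 11 → 12 → 15 → 18 → 19; the branch from 8 is equally long).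

Most likely to fail:

Step 8, the double lithiation–borylation. Two electron-rich benzylic carbamates must both be lithiated and both boronate complexes must rearrange before they revert, or the diastereomeric purity is lost. The fallback sets out from diol 11. Both alcohols are acylated with 2,4,6-triisopropylbenzoyl chloride and NaH (retention) to give the bis(2,4,6-triisopropylbenzoate) F1. Its benzylic positions are lithiated with s-BuLi/TMEDA in Et2O at −78 °C and treated with 4. The hindered benzoate is a much better leaving group than the carbamate, so the 1,2-shift runs at low temperature without additive, and the route is rejoined at 15.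

Step 9, the double Zweifel olefination. Two hindered tertiary boronic esters must form vinyl complexes, and I2 is used next to four trisubstituted alkenes. The fallback sets out from 15 and avoids iodine. Matteson homologation with LiCHCl2 (CH2Cl2, n-BuLi, THF, −100 °C, then ZnCl2) gives the bis(α-chloroalkyl pinacol boronate) F2, the tertiary group migrating with retention. Oxidation with NaBO3 in THF/H2O collapses it to the non-enolisable dialdehyde F3. Wittig methylenation with Ph3P=CH2 rejoins the route at 18.

Step 10, the global MOM cleavage. Brønsted acid could hydrate or cyclise the polyene chains, and the free catechol is air-sensitive. The fallback sets out from 18 and uses silyl transfer instead of protic acid. TMSOTf with 2,2'-bipyridyl in CH2Cl2 at 0 °C converts the three aryl MOM ethers into the tris(trimethylsilyl) ether F4. This is hydrolysed at neutral pH (THF/H2O, degassed) and returns to the route at 19.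

Further compounds
F1 | step 8 | bis(2,4,6-triisopropylbenzoate) of diol 11; ring A carbinol (R), ring B carbinol (S) | C[C@@H](OC(=O)c1c(C(C)C)cc(C(C)C)cc1C(C)C)c1cc(OCOC)c(OCOC)c(Oc2cccc([C@H](C)OC(=O)c3c(C(C)C)cc(C(C)C)cc3C(C)C)c2OCOC)c1
F2 | step 9 | bis(α-chloroalkyl pinacol boronate): each quaternary carbon of 15 now bonded to CHCl(Bpin), CHCl centres undefined | C[C@@](CC/C=C(\C)CCC=C(C)C)(C(Cl)B1OC(C)(C)C(C)(C)O1)c1cc(OCOC)c(OCOC)c(Oc2cccc([C@](CC/C=C(\C)CCC=C(C)C)(C)C(Cl)B3OC(C)(C)C(C)(C)O3)c2OCOC)c1
F3 | step 9 | dialdehyde: each quaternary carbon bears CHO in place of Bpin; (S) at ring A, (R) at ring B by CIP | C[C@@](CC/C=C(\C)CCC=C(C)C)(C=O)c1cc(OCOC)c(OCOC)c(Oc2cccc([C@](CC/C=C(\C)CCC=C(C)C)(C)C=O)c2OCOC)c1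
F4 | step 10 | tris(trimethylsilyl) ether of 19 | C=C[C@@](C)(CC/C=C(\C)CCC=C(C)C)c1cc(O[Si](C)(C)C)c(O[Si](C)(C)C)c(Oc2cccc([C@](C)(C=C)CC/C=C(\C)CCC=C(C)C)c2O[Si](C)(C)C)c1
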